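**Retrosynthetic overview**

- Feature: in the ten-membered carbocycle C1–C10, the cis-trisubstituted C4=C5 olefin (C4 carries C15) meets the unfunctionalised C3H2–C2H2 bridge, so the C3(sp3)–C4(sp2) ring bond lies remote from the stereocentres C6–C9 and from the trans-fused 6,12-γ-lactone (O–C6–C7–C11–C12).
- Last ring: C3–C4 by intramolecular B-alkyl Suzuki coupling of a C3 alkylborane (from the terminal C2=C3 vinyl of the 1(10)Z-diene) with the Z-C4 vinyl iodide; then 8-O-desilylation.
- C6–C7 and the γ-lactone: indium Barbier allylation of (Z)-3-iodobut-2-enal with a ring-locked 3-(bromomethyl)-5,6-dihydropyran-2-one (O9–C12 δ-lactone), then δ→γ acyl shift, which frees 9-OH for acetylation.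
- δ-Lactone: C7–C11 by Morita–Baylis–Hillman reaction and C9–C10 by Nozaki–Hiyama–Kishi coupling on an L-threonate-derived C7–C8–C9 unit; the dienyl iodide comes from acrolein.
- Ring order: temporary δ-lactone, then γ-lactone, then the ten-membered carbocycle.

Key step: step 15

Remark: germacrane numbering is used throughout; the C7 carbinol made in step 7 is carried as an epimer mixture (no descriptor in its SMILES) because C7 becomes sp2 in step 12.

**Route**

Step 1
Reactants: 1 but-2-yn-1-ol
Product: 3 (Z)-3-iodobut-2-en-1-ol, via sodium alkenylalanate chelate 2 (not isolated)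
Conditions: Red-Al, THF, 0 °C → rt; then I2, −78 → 0 °C
Reagents that add atoms: iodine, II
Why: Hydroxyl-directed trans-hydroalumination of the propargylic alcohol places aluminium at C3 in a five-membered chelate, and iodinolysis with retention should give the Z-γ-iodo allylic alcohol that becomes C6–C5=C4(I)–C15.

Step 2
Reactants: 3 (Z)-3-iodobut-2-en-1-ol
Product: 4 (Z)-3-iodobut-2-enal
Conditions: MnO2, CH2Cl2, rt, dark
Reagents that add atoms: none
Why: Heterogeneous MnO2 oxidation of the primary allylic alcohol should stop at the enal without touching the vinyl iodide, and neutral light-free handling limits Z→E isomerisation.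

Step 3
Reactants: 5 ethyl (triphenylphosphoranylidene)acetate; 6 acrolein
Product: 8 ethyl (2Z)-2-iodopenta-2,4-dienoate, via iodo ylide 7 (not isolated)
Conditions: NIS, CH2Cl2, −20 °C; then 6, −20 °C → rt
Reagents that add atoms: N-iodosuccinimide, O=C1CCC(=O)N1I
Why: Iodination of the stabilised ylide (succinimide anion as base) gives the α-iodo ylide, whose Wittig olefination should place the ester trans to the vinyl group as usual for stabilised ylides, so that iodine is cis to the vinyl group (Z).

Step 4
Reactants: 8 ethyl (2Z)-2-iodopenta-2,4-dienoate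
Product: 9 (2Z)-2-iodopenta-2,4-dien-1-ol
Conditions: DIBAL-H, CH2Cl2, −78 °C
Reagents that add atoms: none
Why: DIBAL-H 1,2-reduction of the conjugated ester at low temperature should give the allylic alcohol with the C–I bond and the diene intact.

Step 5
Reactants: 10 methyl 3,4-O-isopropylidene-L-threonate
Product: 11 methyl 2-O-TBS-3,4-O-isopropylidene-L-threonate
Conditions: TBSCl, imidazole, DMF, rt
Reagents that add atoms: tert-butyldimethylsilyl chloride, CC(C)(C)[Si](C)(C)Cl
Why: Standard silylation of the α-hydroxy ester installs the 8-O-TBS group that is kept to the last step and later supports Felkin–Anh control; the threonate C2 centre is C8 of the target.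

Step 6
Reactants: 11 methyl 2-O-TBS-3,4-O-isopropylidene-L-threonate
Product: 12 2-O-TBS-3,4-O-isopropylidene-L-threose
Conditions: DIBAL-H, CH2Cl2, −78 °C; Rochelle salt
Reagents that add atoms: none
Why: Partial DIBAL-H reduction of an α-silyloxy methyl ester at −78 °C should stop at the aldehyde (C7) through the stable tetrahedral aluminate.

Step 7
Reactants: 12 2-O-TBS-3,4-O-isopropylidene-L-threose; 13 1,1,1,3,3,3-hexafluoropropan-2-yl acrylate
Product: 14 Morita–Baylis–Hillman adduct (hexafluoroisopropyl ester; C7 epimers)
Conditions: DABCO, DMF, 0 °C → rt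
Reagents that add atoms: none
Why: The Morita–Baylis–Hillman reaction forms C7–C11 and brings in C12 and C13; the fluorinated acrylate is chosen because it reacts fast (limiting α-epimerisation of the aldehyde) and leaves an activated ester for step 10.

Step 8
Reactants: 14 Morita–Baylis–Hillman adduct
Product: 15 hexafluoroisopropyl 3-hydroxy-2-methylene-5-oxo-4-(TBSO)pentanoate (C7 epimers)
Conditions: H5IO6, EtOAc, rt
Reagents that add atoms: none
Why: Periodic acid should hydrolyse the terminal acetonide and cleave the liberated 1,2-diol in one operation (Malaprade cleavage), unmasking C9 as the α-silyloxy aldehyde while the secondary TBS ether and the ester survive.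

Step 9
Reactants: 15 hexafluoroisopropyl 3-hydroxy-2-methylene-5-oxo-4-(TBSO)pentanoate; 9 (2Z)-2-iodopenta-2,4-dien-1-ol
Product: 16 hexafluoroisopropyl (6Z)-3,5-dihydroxy-6-(hydroxymethyl)-2-methylene-4-(TBSO)nona-6,8-dienoate (8,9-anti; C7 epimers)
Conditions: CrCl2, NiCl2 (cat.), DMSO, rt
Reagents that add atoms: none
Why: In this Nozaki–Hiyama–Kishi coupling the alkenylchromium species from 9 should add to the α-silyloxy aldehyde in the Felkin–Anh sense (C–OTBS anti to the nucleophile), forming C9–C10 with the 8,9-anti (erythro) carbinol and retention of the diene geometry, and it tolerates free hydroxyls, the acrylate and the activated ester.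

Step 10
Reactants: 16 Nozaki–Hiyama–Kishi triol ester
Product: 17 4-hydroxy-6-[(2Z)-1-hydroxypenta-2,4-dien-2-yl]-3-methylene-5-(TBSO)tetrahydropyran-2-one (5,6-trans; C7 epimers)
Conditions: DMAP (cat.), i-Pr2NEt, CH2Cl2 (5 mM), rt
Reagents that add atoms: none
Why: DMAP-catalysed intramolecular transesterification of the activated ester by the 9-OH should close the six-membered lactone (7-OH and 14-OH would need four- and eight-membered rings), which fixes C8 cis to the C12 carbonyl.

Step 11
Reactants: 17 δ-lactone diol; 18 isovaleryl chloride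
Product: 19 14-O-isovalerate of 17
Conditions: 2,4,6-collidine, CH2Cl2, −78 → −40 °C
Reagents that add atoms: none
Why: The primary allylic 14-OH should be acylated selectively over the hindered secondary 7-OH by one equivalent of acid chloride with a hindered base at low temperature.

Step 12
Reactants: 19 14-O-isovalerate of 17
Product: 20 3-(bromomethyl)-5-(TBSO)-6-[(2Z)-1-(3-methylbutanoyloxy)penta-2,4-dien-2-yl]-5,6-dihydro-2H-pyran-2-one (5,6-trans)
Conditions: NBS, Me2S, CH2Cl2, −20 → 0 °C
Reagents that add atoms: N-bromosuccinimide, O=C1CCC(=O)N1Br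
Why: Activation of the Morita–Baylis–Hillman alcohol as an alkoxysulfonium ion (Corey–Kim-type reagent without base) and SN2′ attack of bromide at the exo-methylene should give the conjugated primary allylic bromide, both C7 epimers converging on one compound.

Step 13
Reactants: 20 bromomethyl δ-lactone; 4 (Z)-3-iodobut-2-enal
Product: 22 seco-germacranolide alcohol (6α,12-γ-lactone; 8-OTBS; free 9-OH; 14-O-isovalerate), via δ-lactone carbinol 21 (not isolated)
Conditions: In, THF/sat. aq NH4Cl, rt; then PPTS (cat.), CH2Cl2, 35 °C
Reagents that add atoms: none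
Why: In this indium Barbier 2-(acyl)allylation the ring-locked allylindium species (C8 held trans to the CH2–In carbon) should react through a Zimmerman–Traxler chair with the enal substituent equatorial and on the C7 face anti to the 8-OTBS group, which sets C7 (trans to O8 on the ring) and C6 (anti to C8, the future trans-lactone) and regenerates the exo-methylene, after which acid-catalysed O9→O6 acyl shift to the more stable γ-lactone releases the 9-OH.

Step 14
Reactants: 22 seco-germacranolide alcohol
Product: 23 9-O-acetate of 22 (key-step precursor)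
Conditions: Ac2O, pyridine, DMAP (cat.), CH2Cl2, 0 °C
Reagents that add atoms: acetic anhydride, CC(=O)OC(C)=O
Why: Routine acetylation of the only free hydroxyl group completes the precursor before any base could move the neighbouring silyl group.

Step 15
Reactants: 23 9-O-acetate of 22
Product: 25 8-O-TBS ether of the target, via alkyl-9-BBN borane 24 (not isolated)
Conditions: 9-BBN, THF, 0 °C → rt; then slow addition to Pd(dppf)Cl2 (20 mol%), AsPh3, Cs2CO3, DMF/THF/H2O, rt, final 1 mM
Reagents that add atoms: none
Why: 9-BBN should add anti-Markovnikov to the monosubstituted C2=C3 terminus of the diene (boron at C3), because the trisubstituted C1=C10 and C4=C5 olefins are too hindered and the exo-methylene enoate too electron-poor to compete at 0 °C. Pd(0) then inserts into the C4–I bond with retention of the Z geometry, base-assisted transmetallation transfers the primary C3 alkyl group from the hydroxyborate, and reductive elimination forms C3–C4; the closest known reaction type is the intramolecular B-alkyl Suzuki–Miyaura macrocyclisation. The ten-membered carbocycle is closed end-to-end by this C(sp3)–C(sp2) coupling, with both cis olefins and the trans-fused lactone already in place to bring C3 and C4 together. No stereocentre is formed and C6–C9 are not touched. The step needs chemoselective hydroboration, retention of olefin geometry and cyclisation over oligomerisation, which the steric bias of 9-BBN, the stereoretentive oxidative addition and slow addition at high dilution with a mild carbonate base (sparing acetate, isovalerate and lactone) should secure.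

Step 16
Reactants: 25 8-O-TBS ether of the target
Product: 26 target CNP0603244.1
Conditions: HF·pyridine, pyridine, THF, 0 °C → rt
Reagents that add atoms: none
Why: Fluoride cleavage of the secondary TBS ether under buffered acidic conditions should leave the esters and the exo-methylene lactone untouched and avoid base-induced 9→8 acetyl migration.

**Compound list**

1 | but-2-yn-1-ol | CC#CCO | starting material
2 | sodium alkenylalanate chelate from trans-hydroalumination of 1 (not isolated) | C/C1=C/CO[Al-]1(OCCOC)OCCOC.[Na+] | intermediate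
3 | (Z)-3-iodobut-2-en-1-ol | C/C(I)=C/CO | intermediate
4 | (Z)-3-iodobut-2-enal | C/C(I)=C/C=O | intermediate
5 | ethyl (triphenylphosphoranylidene)acetate | CCOC(=O)C=P(c1ccccc1)(c1ccccc1)c1ccccc1 | starting material
6 | acrolein | C=CC=O | starting material
7 | ethyl iodo(triphenylphosphoranylidene)acetate (not isolated) | CCOC(=O)C(I)=P(c1ccccc1)(c1ccccc1)c1ccccc1 | intermediate
8 | ethyl (2Z)-2-iodopenta-2,4-dienoate | CCOC(=O)/C(I)=C/C=C | intermediate
9 | (2Z)-2-iodopenta-2,4-dien-1-ol | OC/C(I)=C/C=C | intermediate
10 | methyl 3,4-O-isopropylidene-L-threonate, methyl (2R)-2-hydroxy-2-[(4S)-2,2-dimethyl-1,3-dioxolan-4-yl]acetate | COC(=O)[C@H](O)[C@@H]1COC(C)(C)O1 | starting material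
11 | methyl (2R)-2-(tert-butyldimethylsilyloxy)-2-[(4S)-2,2-dimethyl-1,3-dioxolan-4-yl]acetate | COC(=O)[C@H](O[Si](C)(C)C(C)(C)C)[C@@H]1COC(C)(C)O1 | intermediate
12 | (2R)-2-(tert-butyldimethylsilyloxy)-2-[(4S)-2,2-dimethyl-1,3-dioxolan-4-yl]acetaldehyde | O=C[C@H](O[Si](C)(C)C(C)(C)C)[C@@H]1COC(C)(C)O1 | intermediate
13 | 1,1,1,3,3,3-hexafluoropropan-2-yl acrylate | C=CC(=O)OC(C(F)(F)F)C(F)(F)F | starting material
14 | hexafluoroisopropyl 4-[(4S)-2,2-dimethyl-1,3-dioxolan-4-yl]-3-hydroxy-2-methylene-4-(TBSO)butanoate (C7 epimers; C8 as in 12) | C=C(C(=O)OC(C(F)(F)F)C(F)(F)F)C(O)[C@H](O[Si](C)(C)C(C)(C)C)[C@@H]1COC(C)(C)O1 | intermediate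
15 | hexafluoroisopropyl 3-hydroxy-2-methylene-5-oxo-4-(TBSO)pentanoate (C7 epimers; C8 from 10) | C=C(C(=O)OC(C(F)(F)F)C(F)(F)F)C(O)[C@H](O[Si](C)(C)C(C)(C)C)C=O | intermediate
16 | hexafluoroisopropyl (6Z)-3,5-dihydroxy-6-(hydroxymethyl)-2-methylene-4-(TBSO)nona-6,8-dienoate (8,9-anti; C7 epimers) | C=C(C(=O)OC(C(F)(F)F)C(F)(F)F)C(O)[C@H](O[Si](C)(C)C(C)(C)C)[C@H](O)/C(CO)=C\C=C | intermediate
17 | 4-hydroxy-6-[(2Z)-1-hydroxypenta-2,4-dien-2-yl]-3-methylene-5-(TBSO)tetrahydropyran-2-one (5,6-trans; C7 epimers) | C=C1C(=O)O[C@H](/C(CO)=C\C=C)[C@@H](O[Si](C)(C)C(C)(C)C)C1O | intermediate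
18 | isovaleryl chloride | CC(C)CC(Cl)=O | starting material
19 | 14-O-isovalerate of 17 | C=C1C(=O)O[C@H](/C(COC(=O)CC(C)C)=C\C=C)[C@@H](O[Si](C)(C)C(C)(C)C)C1O | intermediate
20 | 3-(bromomethyl)-5-(TBSO)-6-[(2Z)-1-(3-methylbutanoyloxy)penta-2,4-dien-2-yl]-5,6-dihydro-2H-pyran-2-one (5,6-trans) | BrCC1=C[C@H](O[Si](C)(C)C(C)(C)C)[C@H](OC1=O)/C(COC(=O)CC(C)C)=C\C=C | intermediate
21 | δ-lactone carbinol: 4-[(2Z)-1-hydroxy-3-iodobut-2-enyl]-3-methylene analogue of 19 (4,5-trans; 5,6-trans; not isolated) | C=C1C(=O)O[C@H](/C(COC(=O)CC(C)C)=C\C=C)[C@@H](O[Si](C)(C)C(C)(C)C)[C@@H]1[C@H](O)/C=C(/C)I | intermediate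
22 | seco-germacranolide alcohol: trans-6α,12-γ-lactone with (Z)-2-iodoprop-1-enyl at C6, 8-OTBS, free 9-OH, 14-O-isovalerate, 1(10)Z-diene (C6–C9 as in 26) | C=C1C(=O)O[C@H](/C=C(/C)I)[C@H]1[C@H](O[Si](C)(C)C(C)(C)C)[C@H](O)/C(COC(=O)CC(C)C)=C\C=C | intermediate
23 | 9-O-acetate of 22 (key-step precursor) | C=C1C(=O)O[C@H](/C=C(/C)I)[C@H]1[C@H](O[Si](C)(C)C(C)(C)C)[C@H](OC(C)=O)/C(COC(=O)CC(C)C)=C\C=C | intermediate
24 | C3 B-alkyl-9-BBN derivative of 23 (not isolated) | C=C1C(=O)O[C@H](/C=C(/C)I)[C@H]1[C@H](O[Si](C)(C)C(C)(C)C)[C@H](OC(C)=O)/C(COC(=O)CC(C)C)=C\CCB1C2CCCC1CCC2 | intermediate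
25 | 8-O-TBS ether of the target | C=C1C(=O)O[C@@H]2/C=C(/C)CC/C=C(/COC(=O)CC(C)C)[C@@H](OC(C)=O)[C@@H](O[Si](C)(C)C(C)(C)C)[C@@H]12 | intermediate
26 | CNP0603244.1, (6R,7R,8S,9R)-9-acetoxy-8-hydroxy-14-(isovaleryloxy)germacra-1(10)Z,4Z,11(13)-trien-6,12-olide | C=C1C(=O)O[C@@H]2/C=C(/C)CC/C=C(/COC(=O)CC(C)C)[C@@H](OC(C)=O)[C@@H](O)[C@@H]12 | target

**Step count**

Total: 16 steps. Longest linear sequence: 12 steps (steps 5–16, from 10).

**Steps most likely to fail**

Step 15 (ring closure). The strained Z,Z-cyclodecadiene may close more slowly than intermolecular coupling, so oligomers could dominate. The alkylborane may also be lost by protodeboronation, 9-BBN may reduce the exo-methylene enoate, and the aqueous base may cleave or shift the acetate. The fallback keeps the C3–C4 closure but runs it base-free as a Negishi coupling. It sets out from 23: hydroboration as before with perborate oxidation should give the primary C3 alcohol F1; iodine, triphenylphosphine and imidazole (Appel-type) should give the primary iodide F2; zinc dust with LiCl should insert selectively into the alkyl C–I bond to give the alkylzinc iodide F3; slow addition of F3 to a Pd(0)/biarylphosphine catalyst at high dilution should close the ring and return to 25.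

Step 13 (Barbier allylation and acyl shift). In the aqueous medium a loose or boat-like transition state may erode the C6/C7 control, or the aldehyde may attack cis to the silyloxy group. The allylindium species may also lose silyloxide by 1,4-elimination, and the acyl shift may stall because its bicyclic intermediate places the C9 dienyl group endo. The fallback uses a preformed, configurationally fixed allylboron reagent in a tight type-I transition state. It sets out from 19: acetylation should give the allylic acetate F4; copper-catalysed SN2′ borylation with bis(pinacolato)diboron should give the 3-(pinacolborylmethyl) lactone F5; Sc(OTf)3-catalysed allylboration of 4 in toluene should give 21 after work-up, and the same acid-catalysed acyl shift returns to 22.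

Step 9 (Nozaki–Hiyama–Kishi coupling). Felkin–Anh discrimination may be insufficient, possibly disturbed by chelation of chromium by the free 7-OH, giving C9 epimers. The fallback sets C9 by reagent-controlled ketone reduction instead of by the C–C bond formation. It sets out from 16 as its C9 epimer mixture: selective acylation of the primary 14-OH with 18 and collidine should give the isovalerate F6; MnO2 should oxidise the dienylic 9-OH selectively to the dienone F7; Corey–Bakshi–Shibata reduction with catecholborane ((R)-oxazaborolidine, if the dienyl group acts as the larger substituent) should give the 9R carbinol F8; DMAP-catalysed lactonisation of F8 returns to 19.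

**Further compounds**

F1 | step 15 | C3 primary alcohol from hydroboration–oxidation of 23 | C=C1C(=O)O[C@H](/C=C(/C)I)[C@H]1[C@H](O[Si](C)(C)C(C)(C)C)[C@H](OC(C)=O)/C(COC(=O)CC(C)C)=C\CCO
F2 | step 15 | C3 primary iodide | C=C1C(=O)O[C@H](/C=C(/C)I)[C@H]1[C@H](O[Si](C)(C)C(C)(C)C)[C@H](OC(C)=O)/C(COC(=O)CC(C)C)=C\CCI
F3 | step 15 | C3 alkylzinc iodide | C=C1C(=O)O[C@H](/C=C(/C)I)[C@H]1[C@H](O[Si](C)(C)C(C)(C)C)[C@H](OC(C)=O)/C(COC(=O)CC(C)C)=C\CC[Zn]I
F4 | step 13 | 7-O-acetate of 19 | C=C1C(=O)O[C@H](/C(COC(=O)CC(C)C)=C\C=C)[C@@H](O[Si](C)(C)C(C)(C)C)C1OC(C)=O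
F5 | step 13 | 3-(pinacolborylmethyl) analogue of 20 | CC1(C)OB(CC2=C[C@H](O[Si](C)(C)C(C)(C)C)[C@H](OC2=O)/C(COC(=O)CC(C)C)=C\C=C)OC1(C)C
F6 | step 9 | 14-O-isovalerate of 16 (C9 and C7 epimers) | C=C(C(=O)OC(C(F)(F)F)C(F)(F)F)C(O)[C@H](O[Si](C)(C)C(C)(C)C)C(O)/C(COC(=O)CC(C)C)=C\C=C
F7 | step 9 | C9 dienone from F6 | C=C(C(=O)OC(C(F)(F)F)C(F)(F)F)C(O)[C@H](O[Si](C)(C)C(C)(C)C)C(=O)/C(COC(=O)CC(C)C)=C\C=C
F8 | step 9 | 9R carbinol (14-O-isovalerate of 16, single C9 epimer) | C=C(C(=O)OC(C(F)(F)F)C(F)(F)F)C(O)[C@H](O[Si](C)(C)C(C)(C)C)[C@H](O)/C(COC(=O)CC(C)C)=C\C=C
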